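## The problem

Locants follow carotenoid usage: C1–C6 are the atoms of ring A in the dione half (methyls C16 and C17 on C1, C18 on C5), C7–C15 its chain, and primed numbers belong to the half that ends in the hydroxylated ring B.

1. The target is a C40 chain compound. Two trimethylcyclohexene rings are joined by an 18-carbon chain C7–C7' that carries seven E double bonds (C9=C10 to C9'=C10'), four methyl branches, a ketone at C8 and a triple bond C7'≡C8'. The chain has to be joined at the right places without loss of any alkene geometry.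
2. The ring A end is a cross-conjugated dienedione (C3=O, C4=C5, exocyclic C6=C7, C8=O). Its C6=C7 bond is trisubstituted, sits on a carbon flanked by the quaternary C1, and must be Z (C8 on the side of C5). No carbonyl olefination at such a hindered ring carbon can be expected to deliver that geometry.
3. This end is also the fragile one. It is a Michael acceptor at C4, C6 and C7 and along the polyenone, so it will not survive ylides, alkoxides or strong acid for long.
4. The only stereocentre is C3' (R) in ring B. It is far from every other functional group, can neither control nor be controlled by anything else, and must be set by a reagent or an enzyme and then simply carried.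
5. C9'=C10', next to the triple bond, is liable to lose its geometry whenever C11' becomes an allylic anion (an ylide). The polyene as a whole is sensitive to acid, light and oxygen.
6. The feature that makes the key step possible: C6 lies between the quaternary C1 and the trigonal C5, so a hydroxyl on C6 has no β-hydrogen and can leave only by a 1,3-shift. The array C6=C7–C8(=O) is the 1,3-oxygen-transposed isomer of a carbinol C6(OH)–C7≡C8, which is the same ring–C≡C junction that C6'–C7'≡C8' already shows at the other end.

## Retrosynthesis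

**Target 24 to carbinol 22 (no skeletal bond cut; C8=O and C6=C7 traded for C6–OH and C7≡C8).** The neighbouring cuts are olefination at C6=C7, acylation at C7–C8 and vinyl–acyl coupling at C8–C9. All of them have to build the labile dienedione and its geometry directly on a hindered carbon. The isomerisation instead takes it from an isomeric tertiary propargylic carbinol. 22 is much simpler to make: it has no exocyclic geometry, its C6 configuration is irrelevant (both epimers converge), it contains no Michael acceptor besides a plain ring enone, and its chain is a symmetrical bis-alkynyl heptaene. The forward reaction must be a Meyer–Schuster rearrangement that touches only the alkyne bearing a propargylic hydroxyl, under conditions that avoid carbocations.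

**22 to 21 (C3 dioxolane and C3' triethylsilyl ether).** Both groups are acid-labile and fall in one mild operation. They keep the ring ketone and the secondary alcohol inert during the base-mediated chain assembly.

**21 to C25 phosphonate 19 and aldehyde 13 (C11=C12).** The phosphorus sits on the chain piece and the carbonyl on the C15 piece. This way C9=C10, whose geometry is bought with the starting enynol, is never part of an allylic anion. Ring A travels as the robust ketal carbinol. The forward reaction is an E-selective Horner–Wadsworth–Emmons olefination.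

**19 to bisphosphonate 17 and aldehyde 9 (C11'=C12').** The argument is the same, and it matters more here: C9'=C10' next to the alkyne would scramble in a C15 ylide. 17 is a symmetrical C10 linchpin, and the forward reaction is a mono-olefination with the linchpin in excess.

**13 via diol 12 to ketone 10 and enynol 7 (C6–C7).** An sp nucleophile is small enough for the carbonyl between C1 and C5, and its addition is irreversible. 10 is the mono-ketal of ketoisophorone 1, in which the unhindered carbonyl is masked so that only the correct one is left.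

**9 via alcohol 8 to triflate 6 and the same enynol 7 (C6'–C7').** The ring ketone has a single enolisable position, so the tetrasubstituted enol triflate is unambiguous and Sonogashira coupling gives the enyne directly. 6 comes from silyl ether 4 and hydroxy ketone 3, and 3 from the same diketone 1 by an enzymatic double reduction that sets C3'.

**17 via dibromide 16 and diol 15 to dialdehyde 14.** These are standard functional-group changes on the commercial C10 unit.

The whole skeleton thus comes from three commercial compounds: 1 (twice), 7 (twice) and 14.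

## Roads not taken

**Alternative 1:** the most obvious plan cuts C11=C12 and C11'=C12' with both end groups finished. It is a double Wittig reaction of dialdehyde 14 with the C15 phosphonium salts A1 (dienedione end) and A2 (acetylenic end).
- A1 must first be made by olefination of the most hindered carbonyl of 1, with no control of the C6=C7 geometry.
- The carbanion needed at C11 of A1 is conjugated through C9=C10 with the C8 ketone. It is therefore stabilised and sluggish, and it sits in a molecule full of Michael acceptors under alkoxide conditions.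
- The carbanion from A2 is an allyl anion next to the alkyne and is liable to scramble C9'=C10'.
- The chosen plan keeps both termini as inert alkynyl units, puts the phosphorus on the linchpin, and creates the dienedione last under neutral catalysis.

**Alternative 2:** cut C7–C8 and C8–C9 and use carbon monoxide as C8. This is a three-component carbonylative Stille coupling of the exocyclic vinyl iodide A3 with the C31 polyenyl stannane A4, with retention of both alkene geometries.
- It is convergent, but the Z geometry of A3 is the unsolved problem moved to a smaller molecule. C6 is a ring carbon, so no alkyne hydrometalation can set it.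
- A4 is a protodestannylation-prone polyene that needs a route as long as the one to 22.
- Direct coupling without carbon monoxide insertion would compete in the last step.
- The isomerisation of 22 needs no stereodefined vinyl partner at all.

**Alternative 3:** cut C6–C7 in the aldol sense. The enolate of the C31 methyl ketone A5 is added to ketone 10, and the resulting ketol A6 is then dehydrated.
- Addition of a ketone enolate to a carbonyl flanked by a quaternary carbon is reversible and unfavourable.
- A5 also enolises through its C19 methyl.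
- A6 can revert by retro-aldol cleavage under the basic conditions of dehydration, which in any case has no control over the geometry.
- The chosen plan makes the same C6–C7 bond with an acetylide, irreversibly. It then moves the oxygen from C6 to C8 instead of losing it, in a step whose mechanism gives a handle on geometry.

Key step: step 15

Remark on the chemistry: C6 of 12, 13, 21 and 22 is a carbinol stereocentre formed without control. Both configurations are carried together because step 15 makes C6 trigonal.

## Steps

Step 1
Reactants: 1 2,6,6-trimethylcyclohex-2-ene-1,4-dione (ketoisophorone)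
Product: 3 (4R,6R)-4-hydroxy-2,2,6-trimethylcyclohexan-1-one, via (6R)-levodione 2 (not isolated)
Conditions: ene-reductase (Old Yellow Enzyme family), NADP+ (cat.), D-glucose, glucose dehydrogenase, phosphate buffer pH 7, 30 °C; then ketoreductase of the short-chain dehydrogenase class (levodione reductase type), NAD+ (cat.), same pot
Reagents that add atoms: none
Why: Enzymatic cascade of ene-reductase and ketoreductase: the first enzyme reduces the C=C bond of the ene-dione to (6R)-2, the second reduces only the unhindered C4 carbonyl from one face to the (4R)-alcohol, a pair of selectivities no small reagent offers. C4 becomes C3' of the target and the C6 centre is erased later.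

Step 2
Reactants: 3 (4R,6R)-4-hydroxy-2,2,6-trimethylcyclohexan-1-one
Product: 4 (4R,6R)-2,2,6-trimethyl-4-(triethylsilyloxy)cyclohexan-1-one
Conditions: Et3SiCl, imidazole, DMF, 0 °C to rt
Reagents that add atoms: chlorotriethylsilane CC[Si](Cl)(CC)CC
Why: Standard silylation of a secondary alcohol. The triethylsilyl ether survives amide bases, amines, MnO2 and alkoxides, and falls with the ketal in step 14.

Step 3
Reactants: 4 (4R,6R)-2,2,6-trimethyl-4-(triethylsilyloxy)cyclohexan-1-one
Product: 6 (4R)-2,6,6-trimethyl-4-(triethylsilyloxy)cyclohex-1-en-1-yl trifluoromethanesulfonate, via lithium enolate 5 (not isolated)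
Conditions: LiN(i-Pr)2, THF, −78 to 0 °C; then PhNTf2, −78 °C to rt
Reagents that add atoms: N-phenylbis(trifluoromethanesulfonimide) FC(F)(F)S(=O)(=O)N(c1ccccc1)S(=O)(=O)C(F)(F)F
Why: Enolate O-triflation. The ketone has a single α-hydrogen (the other α-carbon is quaternary), so only the tetrasubstituted enol triflate can form, and the silyloxy group is γ to the enolate carbon and cannot be eliminated.

Step 4
Reactants: 6 (4R)-2,6,6-trimethyl-4-(triethylsilyloxy)cyclohex-1-en-1-yl trifluoromethanesulfonate; 7 (2E)-3-methylpent-2-en-4-yn-1-ol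
Product: 8 (2E)-3-methyl-5-[(4R)-2,6,6-trimethyl-4-(triethylsilyloxy)cyclohex-1-en-1-yl]pent-2-en-4-yn-1-ol
Conditions: Pd(PPh3)4 (5 mol%, zerovalent palladium), CuI (10 mol%), i-Pr2NH, THF, rt to 45 °C
Reagents that add atoms: none
Why: Sonogashira coupling of an enol triflate with a terminal enyne forms C6'–C7' and gives the ring B dienyne directly. The E geometry of 7 (the later C9'=C10') is untouched and the free primary alcohol is tolerated.

Step 5
Reactants: 8 (2E)-3-methyl-5-[(4R)-2,6,6-trimethyl-4-(triethylsilyloxy)cyclohex-1-en-1-yl]pent-2-en-4-yn-1-ol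
Product: 9 (2E)-3-methyl-5-[(4R)-2,6,6-trimethyl-4-(triethylsilyloxy)cyclohex-1-en-1-yl]pent-2-en-4-ynal
Conditions: MnO2 (activated, excess), CH2Cl2, rt
Reagents that add atoms: none
Why: Chemoselective MnO2 oxidation of a primary allylic alcohol to the enal under neutral conditions, without change of the C9'=C10' geometry.

Step 6
Reactants: 1 2,6,6-trimethylcyclohex-2-ene-1,4-dione (ketoisophorone)
Product: 10 7,9,9-trimethyl-1,4-dioxaspiro[4.5]dec-6-en-8-one
Conditions: ethylene glycol (1.1 equiv), p-TsOH (cat.), benzene, reflux, Dean–Stark trap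
Reagents that add atoms: ethylene glycol OCCO
Why: Acid-catalysed ketalisation occurs at the carbonyl flanked by CH2 and CH. The carbonyl between the quaternary carbon and the methyl-bearing alkene carbon is too hindered, so exactly the carbonyl that becomes C6 is left free.

Step 7
Reactants: 7 (2E)-3-methylpent-2-en-4-yn-1-ol; 10 7,9,9-trimethyl-1,4-dioxaspiro[4.5]dec-6-en-8-one
Product: 12 (2E)-5-(8-hydroxy-7,9,9-trimethyl-1,4-dioxaspiro[4.5]dec-6-en-8-yl)-3-methylpent-2-en-4-yn-1-ol, via dilithio enynol 11 (not isolated)
Conditions: n-BuLi (2.05 equiv), THF, −78 to −20 °C; then 10, −78 to 0 °C; aq. NH4Cl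
Reagents that add atoms: none
Why: 1,2-Addition of a lithium acetylide (alkoxide–acetylide dianion) to the hindered enone carbonyl forms C6–C7 irreversibly, as in the abscisic acid series. The new carbinol centre is formed as both configurations, which does not matter.

Step 8
Reactants: 12 (2E)-5-(8-hydroxy-7,9,9-trimethyl-1,4-dioxaspiro[4.5]dec-6-en-8-yl)-3-methylpent-2-en-4-yn-1-ol
Product: 13 (2E)-5-(8-hydroxy-7,9,9-trimethyl-1,4-dioxaspiro[4.5]dec-6-en-8-yl)-3-methylpent-2-en-4-ynal
Conditions: MnO2 (activated, excess), CH2Cl2, rt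
Reagents that add atoms: none
Why: MnO2 oxidises only the primary allylic alcohol. The tertiary carbinol and the ketal are inert.

Step 9
Reactants: 14 (2E,4E,6E)-2,7-dimethylocta-2,4,6-trienedial
Product: 15 (2E,4E,6E)-2,7-dimethylocta-2,4,6-triene-1,8-diol
Conditions: NaBH4, MeOH–THF, 0 °C
Reagents that add atoms: none
Why: 1,2-Reduction of both conjugated aldehydes by borohydride. The triene geometry is not affected.

Step 10
Reactants: 15 (2E,4E,6E)-2,7-dimethylocta-2,4,6-triene-1,8-diol
Product: 16 (2E,4E,6E)-1,8-dibromo-2,7-dimethylocta-2,4,6-triene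
Conditions: PBr3, pyridine (cat.), Et2O, −10 °C, dark
Reagents that add atoms: phosphorus tribromide BrP(Br)Br
Why: Conversion of primary allylic alcohols into bromides. The primary, fully conjugated bromide is the thermodynamic allylic isomer, so no transposition is expected.

Step 11
Reactants: 16 (2E,4E,6E)-1,8-dibromo-2,7-dimethylocta-2,4,6-triene
Product: 17 tetraethyl [(2E,4E,6E)-2,7-dimethylocta-2,4,6-triene-1,8-diyl]bis(phosphonate)
Conditions: P(OEt)3 (excess), 110 °C, removal of EtBr
Reagents that add atoms: triethyl phosphite CCOP(OCC)OCC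
Why: Twofold Michaelis–Arbuzov reaction of a primary allylic dibromide gives the symmetrical C10 linchpin.

Step 12
Reactants: 17 tetraethyl [(2E,4E,6E)-2,7-dimethylocta-2,4,6-triene-1,8-diyl]bis(phosphonate); 9 (2E)-3-methyl-5-[(4R)-2,6,6-trimethyl-4-(triethylsilyloxy)cyclohex-1-en-1-yl]pent-2-en-4-ynal
Product: 19 diethyl [(2E,4E,6E,8E,10E)-2,7,11-trimethyl-13-[(4R)-2,6,6-trimethyl-4-(triethylsilyloxy)cyclohex-1-en-1-yl]trideca-2,4,6,8,10-pentaen-12-yn-1-yl]phosphonate, via phosphonate monoanion 18 (not isolated)
Conditions: 17 (3 equiv), KOtBu (1.0 equiv), THF, −30 °C; then 9 (1 equiv), −30 to 0 °C; excess 17 recovered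
Reagents that add atoms: none
Why: Horner–Wadsworth–Emmons olefination of an allylic phosphonate with an enal forms C11'=C12' with E geometry. The excess of the symmetrical linchpin should hold the reaction at the mono-olefination stage, and C9'=C10' belongs to the aldehyde partner and is never part of an allyl anion.

Step 13
Reactants: 19 diethyl [(2E,4E,6E,8E,10E)-2,7,11-trimethyl-13-[(4R)-2,6,6-trimethyl-4-(triethylsilyloxy)cyclohex-1-en-1-yl]trideca-2,4,6,8,10-pentaen-12-yn-1-yl]phosphonate; 13 (2E)-5-(8-hydroxy-7,9,9-trimethyl-1,4-dioxaspiro[4.5]dec-6-en-8-yl)-3-methylpent-2-en-4-ynal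
Product: 21 8-{(3E,5E,7E,9E,11E,13E,15E)-3,7,12,16-tetramethyl-18-[(4R)-2,6,6-trimethyl-4-(triethylsilyloxy)cyclohex-1-en-1-yl]octadeca-3,5,7,9,11,13,15-heptaene-1,17-diyn-1-yl}-7,9,9-trimethyl-1,4-dioxaspiro[4.5]dec-6-en-8-ol, via phosphonate anion 20 (not isolated)
Conditions: KOtBu (1.05 equiv), THF, −40 °C; then 13, −40 to 0 °C, dark
Reagents that add atoms: none
Why: A second Horner–Wadsworth–Emmons olefination forms C11=C12 (E) and completes the C40 skeleton. The tertiary hydroxyl is less acidic than the polyenyl phosphonate and should not quench the anion, and the ketal keeps ring A free of electrophilic sites.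

Step 14
Reactants: 21 8-{(3E,5E,7E,9E,11E,13E,15E)-3,7,12,16-tetramethyl-18-[(4R)-2,6,6-trimethyl-4-(triethylsilyloxy)cyclohex-1-en-1-yl]octadeca-3,5,7,9,11,13,15-heptaene-1,17-diyn-1-yl}-7,9,9-trimethyl-1,4-dioxaspiro[4.5]dec-6-en-8-ol
Product: 22 4-hydroxy-4-{(3E,5E,7E,9E,11E,13E,15E)-18-[(4R)-4-hydroxy-2,6,6-trimethylcyclohex-1-en-1-yl]-3,7,12,16-tetramethyloctadeca-3,5,7,9,11,13,15-heptaene-1,17-diyn-1-yl}-3,5,5-trimethylcyclohex-2-en-1-one
Conditions: pyridinium p-toluenesulfonate (0.3 equiv), acetone–H2O 9:1, 40 °C, argon, dark
Reagents that add atoms: water O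
Why: Mild acid hydrolysis removes the dioxolane and the triethylsilyl ether together. The tertiary carbinol has no β-hydrogen and, once the C3 ketone is free, is deactivated towards ionisation, as in the hydrolysis of abscisic acid ketals.

Step 15
Reactants: 22 4-hydroxy-4-{(3E,5E,7E,9E,11E,13E,15E)-18-[(4R)-4-hydroxy-2,6,6-trimethylcyclohex-1-en-1-yl]-3,7,12,16-tetramethyloctadeca-3,5,7,9,11,13,15-heptaene-1,17-diyn-1-yl}-3,5,5-trimethylcyclohex-2-en-1-one
Product: 24 (4Z)-4-{(3E,5E,7E,9E,11E,13E,15E)-18-[(4R)-4-hydroxy-2,6,6-trimethylcyclohex-1-en-1-yl]-3,7,12,16-tetramethyl-2-oxooctadeca-3,5,7,9,11,13,15-heptaen-17-yn-1-ylidene}-3,5,5-trimethylcyclohex-2-en-1-one, via allenol 23 (not isolated)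
Conditions: ReOCl3(OPPh3)(SMe2) (5 mol%, oxo complex of pentavalent rhenium), DME, 50 °C, argon, dark
Reagents that add atoms: none
Why: Meyer–Schuster rearrangement in its oxo-metal form: the C6 hydroxyl is bound to the Re=O catalyst as a rhenate ester, and a [3,3]-sigmatropic shift through a six-membered O–Re=O···C8 array moves the oxygen from C6 to C8, giving an allenyl rhenate that is released by alcohol exchange as allenol 23 and ketonises by protonation at C7. The closest known reaction type is the oxo-rhenium-, oxo-vanadium- or oxo-molybdenum-catalysed 1,3-transposition of tertiary propargylic alcohols, 1-alkynyl-2,2,6-trimethylcyclohexanols and enyne carbinols included, to enones. No ring is closed and no stereocentre is formed; C6 becomes trigonal, so both C6 epimers of 22 converge on one product. The new stereo-element is the C6=C7 geometry, set when C7 of 23 is protonated in the ring plane: in the allene the two substituents of C8 (OH and C9) stand above and below that plane, the two C1 methyl groups stand above and below it on one flank, and the C18 methyl lies in it on the other flank. The proton should therefore enter through the cleft between the geminal methyl groups while C8 swings to the C5 flank, where its out-of-plane substituents straddle C18, which is the required 6Z geometry; the same contacts should make the twisted 6Z acyl group the resting isomer. The step needs chemoselectivity for C7≡C8, and the substrate secures it because only this alkyne carries a propargylic hydroxyl, whereas C7'≡C8' has none and the C3' hydroxyl is homoallylic and has no [3,3] path. Elimination of the Rupe type is impossible because C6 has no β-hydrogen (C1 quaternary, C5 trigonal), and the C3–C5 enone disfavours ionisation at C6, which keeps the polyene out of carbocation chemistry. Ketonisation of 23 is irreversible and drives the isomerisation.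

## Compound list

1 | 2,6,6-trimethylcyclohex-2-ene-1,4-dione (ketoisophorone) | CC1=CC(=O)CC(C)(C)C1=O | starting material
2 | (6R)-2,2,6-trimethylcyclohexane-1,4-dione ((6R)-levodione, formed in the flask) | C[C@@H]1CC(=O)CC(C)(C)C1=O | intermediate
3 | (4R,6R)-4-hydroxy-2,2,6-trimethylcyclohexan-1-one | C[C@@H]1C[C@@H](O)CC(C)(C)C1=O | intermediate
4 | (4R,6R)-2,2,6-trimethyl-4-(triethylsilyloxy)cyclohexan-1-one | C[C@@H]1C[C@@H](O[Si](CC)(CC)CC)CC(C)(C)C1=O | intermediate
5 | lithium (4R)-2,6,6-trimethyl-4-(triethylsilyloxy)cyclohex-1-en-1-olate (formed in the flask) | [Li]OC1=C(C)C[C@@H](O[Si](CC)(CC)CC)CC1(C)C | intermediate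
6 | (4R)-2,6,6-trimethyl-4-(triethylsilyloxy)cyclohex-1-en-1-yl trifluoromethanesulfonate | O=S(=O)(OC1=C(C)C[C@@H](O[Si](CC)(CC)CC)CC1(C)C)C(F)(F)F | intermediate
7 | (2E)-3-methylpent-2-en-4-yn-1-ol | C#C/C(C)=C/CO | starting material
8 | (2E)-3-methyl-5-[(4R)-2,6,6-trimethyl-4-(triethylsilyloxy)cyclohex-1-en-1-yl]pent-2-en-4-yn-1-ol | OC/C=C(\C)C#CC1=C(C)C[C@@H](O[Si](CC)(CC)CC)CC1(C)C | intermediate
9 | (2E)-3-methyl-5-[(4R)-2,6,6-trimethyl-4-(triethylsilyloxy)cyclohex-1-en-1-yl]pent-2-en-4-ynal | O=C/C=C(\C)C#CC1=C(C)C[C@@H](O[Si](CC)(CC)CC)CC1(C)C | intermediate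
10 | 7,9,9-trimethyl-1,4-dioxaspiro[4.5]dec-6-en-8-one | CC1=CC2(OCCO2)CC(C)(C)C1=O | intermediate
11 | dilithium salt of (2E)-3-methylpent-2-en-4-yn-1-ol (lithium alkoxide and lithium acetylide, formed in the flask) | [Li]C#C/C(C)=C/CO[Li] | intermediate
12 | (2E)-5-(8-hydroxy-7,9,9-trimethyl-1,4-dioxaspiro[4.5]dec-6-en-8-yl)-3-methylpent-2-en-4-yn-1-ol (both configurations at the carbinol carbon) | OC/C=C(\C)C#CC1(O)C(C)=CC2(OCCO2)CC1(C)C | intermediate
13 | (2E)-5-(8-hydroxy-7,9,9-trimethyl-1,4-dioxaspiro[4.5]dec-6-en-8-yl)-3-methylpent-2-en-4-ynal (both configurations at the carbinol carbon) | O=C/C=C(\C)C#CC1(O)C(C)=CC2(OCCO2)CC1(C)C | intermediate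
14 | (2E,4E,6E)-2,7-dimethylocta-2,4,6-trienedial | O=C/C(C)=C/C=C/C=C(\C)C=O | starting material
15 | (2E,4E,6E)-2,7-dimethylocta-2,4,6-triene-1,8-diol | OC/C(C)=C/C=C/C=C(\C)CO | intermediate
16 | (2E,4E,6E)-1,8-dibromo-2,7-dimethylocta-2,4,6-triene | BrC/C(C)=C/C=C/C=C(\C)CBr | intermediate
17 | tetraethyl [(2E,4E,6E)-2,7-dimethylocta-2,4,6-triene-1,8-diyl]bis(phosphonate) | CCOP(=O)(OCC)C/C(C)=C/C=C/C=C(\C)CP(=O)(OCC)OCC | intermediate
18 | potassium salt of the monoanion of 17 (carbanion at one P–CH2, formed in the flask) | [K+].CCOP(=O)(OCC)[CH-]/C(C)=C/C=C/C=C(\C)CP(=O)(OCC)OCC | intermediate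
19 | diethyl [(2E,4E,6E,8E,10E)-2,7,11-trimethyl-13-[(4R)-2,6,6-trimethyl-4-(triethylsilyloxy)cyclohex-1-en-1-yl]trideca-2,4,6,8,10-pentaen-12-yn-1-yl]phosphonate | CCOP(=O)(OCC)C/C(C)=C/C=C/C=C(C)/C=C/C=C(\C)C#CC1=C(C)C[C@@H](O[Si](CC)(CC)CC)CC1(C)C | intermediate
20 | potassium salt of the anion of 19 (carbanion at P–CH2, formed in the flask) | [K+].CCOP(=O)(OCC)[CH-]/C(C)=C/C=C/C=C(C)/C=C/C=C(\C)C#CC1=C(C)C[C@@H](O[Si](CC)(CC)CC)CC1(C)C | intermediate
21 | 8-{(3E,5E,7E,9E,11E,13E,15E)-3,7,12,16-tetramethyl-18-[(4R)-2,6,6-trimethyl-4-(triethylsilyloxy)cyclohex-1-en-1-yl]octadeca-3,5,7,9,11,13,15-heptaene-1,17-diyn-1-yl}-7,9,9-trimethyl-1,4-dioxaspiro[4.5]dec-6-en-8-ol (both configurations at C6) | CC1=CC2(OCCO2)CC(C)(C)C1(O)C#C/C(C)=C/C=C/C(C)=C/C=C/C=C(C)/C=C/C=C(\C)C#CC1=C(C)C[C@@H](O[Si](CC)(CC)CC)CC1(C)C | intermediate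
22 | 4-hydroxy-4-{(3E,5E,7E,9E,11E,13E,15E)-18-[(4R)-4-hydroxy-2,6,6-trimethylcyclohex-1-en-1-yl]-3,7,12,16-tetramethyloctadeca-3,5,7,9,11,13,15-heptaene-1,17-diyn-1-yl}-3,5,5-trimethylcyclohex-2-en-1-one (both configurations at C6) | CC1=CC(=O)CC(C)(C)C1(O)C#C/C(C)=C/C=C/C(C)=C/C=C/C=C(C)/C=C/C=C(\C)C#CC1=C(C)C[C@@H](O)CC1(C)C | intermediate
23 | allenol C6=C7=C8(OH): 4-{(3E,5E,7E,9E,11E,13E,15E)-2-hydroxy-18-[(4R)-4-hydroxy-2,6,6-trimethylcyclohex-1-en-1-yl]-3,7,12,16-tetramethyloctadeca-1,3,5,7,9,11,13,15-octaen-17-yn-1-ylidene}-3,5,5-trimethylcyclohex-2-en-1-one (formed in the flask) | CC1=CC(=O)CC(C)(C)C1=C=C(O)/C(C)=C/C=C/C(C)=C/C=C/C=C(C)/C=C/C=C(\C)C#CC1=C(C)C[C@@H](O)CC1(C)C | intermediate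
24 | (4Z)-4-{(3E,5E,7E,9E,11E,13E,15E)-18-[(4R)-4-hydroxy-2,6,6-trimethylcyclohex-1-en-1-yl]-3,7,12,16-tetramethyl-2-oxooctadeca-3,5,7,9,11,13,15-heptaen-17-yn-1-ylidene}-3,5,5-trimethylcyclohex-2-en-1-one | CC1=CC(=O)CC(C)(C)/C1=C/C(=O)/C(C)=C/C=C/C(C)=C/C=C/C=C(C)/C=C/C=C(\C)C#CC1=C(C)C[C@@H](O)CC1(C)C | target

## Step count and risks

Total step count: 15. Longest linear sequence: 9 steps (steps 1–5 and 12–15).

**Step 15 (key step).** Most likely to go wrong:
- Poor control of the direction of C7 protonation during ketonisation of the allenol, which would give much of the 6E geometry.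
- Lewis-acid-induced geometric isomerisation or decomposition of the polyenyne at 50 °C.

Fallback: carry out the transposition before the chain is built, where isomers can be separated and recycled on a small molecule. Setting out from 13, aqueous HCl in acetone should remove the ketal to give the hydroxy enone aldehyde (2E)-5-(1-hydroxy-2,6,6-trimethyl-4-oxocyclohex-2-en-1-yl)-3-methylpent-2-en-4-ynal F1. The same oxo-rhenium catalysis (or plain acid catalysis, since no polyene is present) should convert it into the dienedione aldehyde (2E)-3-methyl-4-oxo-5-[(1Z)-2,6,6-trimethyl-4-oxocyclohex-2-en-1-ylidene]pent-2-enal F2. Its 6Z and 6E isomers would be separated by chromatography, and the 6E fraction re-equilibrated with a trace of iodine in light and recycled. Horner–Wadsworth–Emmons olefination of anion 20 with F2 at −78 °C (the aldehyde being far more electrophilic than the two hindered ketones) should give the triethylsilyl ether of the target F3. Buffered HF·pyridine then leads back to 24.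

**Step 14.** Most likely to go wrong: acid-induced ionisation of the C6 carbinol while the dioxolane is still in place, giving a cation delocalised into the polyenyne, with loss of the hydroxyl or scrambling of alkene geometry.

Fallback: take the ketal off at the C15 stage and leave only a fluoride deprotection for the C40 stage. Setting out from 13, hydrolysis gives F1 as above. Olefination of anion 20 with F1 (ring enones are tolerated in carotenoid olefinations) should give the triethylsilyl ether of 22 F4. Bu4NF buffered with acetic acid then returns to 22.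

**Step 13.** Most likely to go wrong: base-induced damage to aldehyde 13 before it is olefinated. This could be γ-deprotonation at the C9 methyl with loss of the C9=C10 geometry, or retro-addition of the tertiary propargylic alkoxide.

Fallback: attach ring A last. Setting out from 7, MnO2 oxidation gives (2E)-3-methylpent-2-en-4-ynal F5. Olefination of anion 20 with F5 should give the C31 terminal alkyne that carries ring B F6. Deprotonation of F6 with LiN(SiMe3)2 and addition to ketone 10, the same bond formation as in step 7, returns to 21.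

**Step 12.** Most likely to go wrong: over-reaction of the symmetrical linchpin (olefination at both phosphonate ends), which consumes two molecules of the chiral aldehyde 9 and complicates separation.

Fallback: let the statistical event fall on a cheap achiral partner and attach ring B last. Setting out from 17 (in excess) and F5, mono-olefination should give the C16 phosphonate with a terminal alkyne, diethyl [(2E,4E,6E,8E,10E)-2,7,11-trimethyltrideca-2,4,6,8,10-pentaen-12-yn-1-yl]phosphonate F7. Olefination of its anion with 13 gives the C31 terminal alkyne that carries ring A F8. Sonogashira coupling of F8 with triflate 6, the same bond formation as in step 4, returns to 21.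

## Further compounds

F1 | step 15 | (2E)-5-(1-hydroxy-2,6,6-trimethyl-4-oxocyclohex-2-en-1-yl)-3-methylpent-2-en-4-ynal | O=C/C=C(\C)C#CC1(O)C(C)=CC(=O)CC1(C)C
F2 | step 15 | (2E)-3-methyl-4-oxo-5-[(1Z)-2,6,6-trimethyl-4-oxocyclohex-2-en-1-ylidene]pent-2-enal | CC1=CC(=O)CC(C)(C)/C1=C/C(=O)/C(C)=C/C=O
F3 | step 15 | triethylsilyl ether of 24 at the ring B hydroxyl | CC1=CC(=O)CC(C)(C)/C1=C/C(=O)/C(C)=C/C=C/C(C)=C/C=C/C=C(C)/C=C/C=C(\C)C#CC1=C(C)C[C@@H](O[Si](CC)(CC)CC)CC1(C)C
F4 | step 14 | triethylsilyl ether of 22 at the ring B hydroxyl | CC1=CC(=O)CC(C)(C)C1(O)C#C/C(C)=C/C=C/C(C)=C/C=C/C=C(C)/C=C/C=C(\C)C#CC1=C(C)C[C@@H](O[Si](CC)(CC)CC)CC1(C)C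
F5 | step 13 | (2E)-3-methylpent-2-en-4-ynal | C#C/C(C)=C/C=O
F6 | step 13 | triethyl{[(1R)-4-[(3E,5E,7E,9E,11E,13E,15E)-3,7,12,16-tetramethyloctadeca-3,5,7,9,11,13,15-heptaene-1,17-diyn-1-yl]-3,5,5-trimethylcyclohex-3-en-1-yl]oxy}silane (C31 terminal alkyne with ring B) | C#C/C(C)=C/C=C/C(C)=C/C=C/C=C(C)/C=C/C=C(\C)C#CC1=C(C)C[C@@H](O[Si](CC)(CC)CC)CC1(C)C
F7 | step 12 | diethyl [(2E,4E,6E,8E,10E)-2,7,11-trimethyltrideca-2,4,6,8,10-pentaen-12-yn-1-yl]phosphonate | CCOP(=O)(OCC)C/C(C)=C/C=C/C=C(C)/C=C/C=C(\C)C#C
F8 | step 12 | 7,9,9-trimethyl-8-[(3E,5E,7E,9E,11E,13E,15E)-3,7,12,16-tetramethyloctadeca-3,5,7,9,11,13,15-heptaene-1,17-diyn-1-yl]-1,4-dioxaspiro[4.5]dec-6-en-8-ol (C31 terminal alkyne with ring A) | CC1=CC2(OCCO2)CC(C)(C)C1(O)C#C/C(C)=C/C=C/C(C)=C/C=C/C=C(C)/C=C/C=C(\C)C#C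
A1 | alternative 1 | {(2E)-3-methyl-4-oxo-5-[(1Z)-2,6,6-trimethyl-4-oxocyclohex-2-en-1-ylidene]pent-2-en-1-yl}triphenylphosphonium bromide | CC1=CC(=O)CC(C)(C)/C1=C/C(=O)/C(C)=C/C[P+](c1ccccc1)(c1ccccc1)c1ccccc1.[Br-]
A2 | alternative 1 | {(2E)-5-[(4R)-4-hydroxy-2,6,6-trimethylcyclohex-1-en-1-yl]-3-methylpent-2-en-4-yn-1-yl}triphenylphosphonium bromide | C(/C=C(\C)C#CC1=C(C)C[C@@H](O)CC1(C)C)[P+](c1ccccc1)(c1ccccc1)c1ccccc1.[Br-]
A3 | alternative 2 | (4Z)-4-(iodomethylidene)-3,5,5-trimethylcyclohex-2-en-1-one | CC1=CC(=O)CC(C)(C)/C1=C/I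
A4 | alternative 2 | tributyl{(2E,4E,6E,8E,10E,12E,14E)-17-[(4R)-4-hydroxy-2,6,6-trimethylcyclohex-1-en-1-yl]-6,11,15-trimethylheptadeca-2,4,6,8,10,12,14-heptaen-16-yn-2-yl}stannane | CCCC[Sn](CCCC)(CCCC)/C(C)=C/C=C/C(C)=C/C=C/C=C(C)/C=C/C=C(\C)C#CC1=C(C)C[C@@H](O)CC1(C)C
A5 | alternative 3 | (3E,5E,7E,9E,11E,13E,15E)-18-[(4R)-4-hydroxy-2,6,6-trimethylcyclohex-1-en-1-yl]-3,7,12,16-tetramethyloctadeca-3,5,7,9,11,13,15-heptaen-17-yn-2-one | CC(=O)/C(C)=C/C=C/C(C)=C/C=C/C=C(C)/C=C/C=C(\C)C#CC1=C(C)C[C@@H](O)CC1(C)C
A6 | alternative 3 | 4-hydroxy-4-{(3E,5E,7E,9E,11E,13E,15E)-18-[(4R)-4-hydroxy-2,6,6-trimethylcyclohex-1-en-1-yl]-3,7,12,16-tetramethyl-2-oxooctadeca-3,5,7,9,11,13,15-heptaen-17-yn-1-yl}-3,5,5-trimethylcyclohex-2-en-1-one | CC1=CC(=O)CC(C)(C)C1(O)CC(=O)/C(C)=C/C=C/C(C)=C/C=C/C=C(C)/C=C/C=C(\C)C#CC1=C(C)C[C@@H](O)CC1(C)C
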